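## Structural features

The target is a flavanone (2-arylchroman-4-one; numbering O1, C2, C3, C4, C4a, C5–C8, C8a). A fully substituted phloroglucinol-type ring A is fused to the dihydropyranone ring C, which carries a 2,4-dihydroxyphenyl ring B at C2. Ring A has free hydroxyls at C5 and C7, an (E)-3-methylbut-1-enyl group at C6 between them, and a prenyl (3-methylbut-2-enyl) group at C8 next to O1. C2 (S) is the only stereocentre of the target; in the cycloadduct it has a 1,3-partner at C4, which is later erased. C2 is a doubly donor-activated benzylic ether β to the C4 carbonyl, so it can be lost by retro-oxa-Michael opening under base or by O1–C2 ionisation under acid. The fragile groups are the prenyl alkene (acid- or halonium-induced ring closure onto a neighbouring phenol), the electron-rich conjugated C6 alkene, the four phenols and the MOM acetals that mask them. The real difficulty is twofold: placing two different five-carbon side chains on ring A with one defined oxygen left free to become O1, and creating C2 in one absolute configuration without equilibrating chalcone chemistry. The key step exploits that C4–C4a–C8a–O1 is the four-atom heterodiene of an ortho-quinone methide on ring A, while C2–C3 is the vinyl group of a 2,4-dioxygenated styrene whose polarisation puts ring B on C2.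

## Logic of the disconnections

**19 from 18.** The four phenolic O–CH2 bonds of the MOM acetals are cut last. The acetals keep ring A a poor leaving group for O1–C2 and keep the phenols away from the side chains while C4 is adjusted. Once the C4 carbonyl is present, ring A is a vinylogous ester array and should tolerate methanolic acid. The demand is an acid strong enough for the ring B acetals yet mild towards the prenyl group, the C6 alkene and C2.

**18 from 17 from 16.** The C4 carbonyl is traced to the carbinol and this to the methyl ether. C4 of 16 is an ether carbon at the alcohol oxidation level, not at the ketone level, so one oxidation after ring formation is unavoidable. There is no skeletal gain, but the target is linked to the cycloadduct. The exchange must ionise C4–O only, never O1–C2, and the oxidant must spare two alkenes and three electron-rich arenes.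

**16 from 9, 12 and 13.** O1–C2 and C3–C4 are cut together. This removes ring C and both stereocentres and divides the molecule into a ring A piece (9), a ring B piece (12) and the donor of the ether group (13). The cut follows the natural polarity: C4 is electrophilic once 9 is ionised, and the terminal carbon of 12 is nucleophilic. The forward step must control the absolute configuration and take 12 in preference to the two alkenes of 9. The C4 epimers of 16 need not share the C2 configuration, because a chiral catalyst that fixes the C4 face gives (2S) in the cis adduct and (2R) in the trans adduct. The 2,4-cis isomer is therefore isolated before C4 is levelled.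

**9 from 7 and 8; 7 from 6.** The aryl–alkenyl bond at C6 of the flavanone (C5 of the aldehyde ring) is cut to an aryl iodide and an (E)-alkenylboronate, so the alkene geometry is bought. The iodide comes from the corresponding C–H. An electrophile cannot reliably tell apart the two aromatic C–H positions of 2, since the free phenol directs ortho, where the prenyl group must go. Iodination is therefore placed after the prenyl group has filled that position, when a single aromatic C–H is left. The demand is that this arene carbon, para to the phenol and flanked by two acetal oxygens, outruns the prenyl alkene and the neighbouring phenol for the iodonium source.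

**6 from 5 from 4 from 2 and 3.** The C8–prenyl bond is cut by a [3,3] retron to the tertiary allyl ether on the oxygen that becomes O1. This ties the free phenol and the prenyl group together as neighbours and so fixes the orientation of ring A. The allyl ether is reached from the propargyl ether because a tertiary allyl halide would not alkylate cleanly. Semi-hydrogenation must stop at the alkene, and the rearrangement must go to the free ortho carbon.

**2 from 1.** Two O–CH2 bonds are cut. The third hydroxyl, chelated to the formyl group, stays free without any differentiation step.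

**12 from 11 from 10.** The vinyl C=C is cut to the aldehyde and a one-carbon ylide, and the two acetals to the diphenol. Full protection includes the chelated 2-hydroxyl.

## Other disconnections considered

**Alternative 1:** Ring A is cut at C4a–C5, with C5–C8 traced to a masked triketide chain on a chiral dihydropyranone that already holds C2.

- **Forward key step:** The dioxinone A2, (2S)-2-[2,4-bis(methoxymethoxy)phenyl]-6-[1-(2,2-dimethyl-4-oxo-4H-1,3-dioxin-6-yl)-4-methylpent-3-enyl]-2,3-dihydro-4H-pyran-4-one, would be heated in toluene. Loss of acetone gives an acylketene, enolisation gives a dienylketene, and 6π-electrocyclisation onto the pyranone α-carbon (C4a) would give the 5,7-dihydroxy-8-prenylflavanone A1.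
- **In its favour:** C2 would come from an established catalytic asymmetric hetero-Diels–Alder reaction of a siloxydiene with 11. This is better founded than the untested induction of step 8, and here the alternative is the better plan. Ring A forms under neutral thermal conditions, and the C4 ketone is present from the start, so steps 9 and 10 would fall away.
- **Against it:** A1 still lacks the C6 alkenyl group. It would have to be added by halogenation and cross-coupling on a flavanone with two free phenols, one beside the prenyl group. This is the problem of step 4 in a harsher form, with the base sensitivity of the β-aryloxy ketone added. A2 needs a long linear build-up, and its 2-aryl-dihydropyranone can open by retro-oxa-Michael reaction near the thermolysis temperature.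
- **Comparison:** On structure it matches rings B and C but not C6. On mechanism a pericyclic cascade replaces a cationic cycloaddition, which is kinder to acid-labile groups. On step economy it would be clearly longer than the eleven steps chosen.

**Alternative 2:** Ring A is cut at C8–C8a and C6–C7 (and C4a–C8a) into a vinylketene and an alkyne.

- **Forward key step:** Heating the cyclobutenone A4, 3-ethoxy-2-[(E)-3-methylbut-1-enyl]cyclobut-2-en-1-one, with the siloxyalkyne A5, triisopropyl[(5-methylhex-4-en-1-yn-1-yl)oxy]silane, would start the benzannulation cascade (ring opening, ketene–alkyne [2+2], second ring opening, 6π-closure). The product would be the phenol A3, 5-ethoxy-4-[(E)-3-methylbut-1-enyl]-2-(3-methylbut-2-enyl)-3-(triisopropylsilyloxy)phenol.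
- **In its favour:** Both side chains arrive on the building blocks and the three oxygens are differentiated from the outset with O1 free. No electrophilic halogen meets the prenyl group. On regiochemical certainty this is better than steps 1 to 5.
- **Against it:** A3 has hydrogen at C4a and no C4, so an ortho-formylation must follow. It then only replaces the preparation of 9; ring C and C2 still need step 8 or an equivalent. The O5 ethyl ether can be cleaved only by boron trihalides or hot thiolate, which the prenyl group, the C6 alkene and the flavanone would not survive. A4 and A5 each need several steps.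
- **Comparison:** On mechanism the thermal cascade is neutral, which equals the mildness of steps 1 to 5. On step economy it would at best equal the five steps to 9 and more probably exceed them. On structure the ethyl ether is a misfit that the chosen MOM pattern avoids.

**Alternative 3:** Ring C is cut at C2–C3.

- **Forward key step:** The diazoketone A7, 2-diazo-1-[2-{[2,4-bis(tert-butyldimethylsilyloxy)phenyl]methoxy}-4,6-bis(tert-butyldimethylsilyloxy)-5-[(E)-3-methylbut-1-enyl]-3-(3-methylbut-2-enyl)phenyl]ethan-1-one, would be decomposed by Rh2(PTTL)4 (divalent rhodium) of the handedness that gives the (2S) ketone. The carbenoid carbon C3 would insert into a benzylic C–H of the O1–CH2–aryl group to give the tetrakis-silyl flavanone A6.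
- **In its favour:** The ring closes with the C4 ketone in place and C2 is set in the same step. The silyl ethers would allow a buffered fluoride endgame with no acid at all. On the last three steps this is better than the chosen plan, and in creating the stereocentre in the ring-closing step it is its equal.
- **Against it:** An acceptor-only carbenoid beside an aryl benzyl ether is expected to attack the O1 lone pair first. The five-membered oxonium ylide would then undergo a [1,2]-benzyl shift to a 2-benzylbenzofuran-3-one. Cyclopropanation of the two alkenes and addition to ring B compete. The required 1,6-insertion is less usual than 1,5, and the very hydridic C–H may react through hydride transfer, with loss of enantiocontrol. A7 needs a hexasubstituted benzoic acid with labile ortho silyl ethers.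
- **Comparison:** On structure it fits the target best, since no C4 adjustment is needed. On mechanism it carries more competing pathways than the ion-pair cycloaddition. On step economy it would be no shorter, because ring A needs the same side-chain chemistry plus a carboxyl group.

Key step: step 8

Assumption: the sense of induction of the chiral phosphoric acid cannot be predicted with confidence; the enantiomer to be used is the one with which the (2S) series predominates.

## Steps

**Step 1**
Reactants: 1 2,4,6-trihydroxybenzaldehyde
Product: 2 2-hydroxy-4,6-bis(methoxymethoxy)benzaldehyde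
Conditions: MOMCl (2.2 equiv), i-Pr2NEt (3 equiv), CH2Cl2, 0 °C → rt
Reagents that add atoms: chloromethyl methyl ether, COCCl
Why: O-alkylation of the two most acidic phenols; after one ortho hydroxyl has reacted, the other is locked in a hydrogen bond to the formyl group and should stay free with limited reagent.

**Step 2**
Reactants: 2 2-hydroxy-4,6-bis(methoxymethoxy)benzaldehyde; 3 3-chloro-3-methylbut-1-yne
Product: 4 4,6-bis(methoxymethoxy)-2-[(2-methylbut-3-yn-2-yl)oxy]benzaldehyde
Conditions: 3 (2.5 equiv), K2CO3, KI, CuI (5 mol%), acetone, 56 °C
Reagents that add atoms: none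
Why: Copper-assisted propargylic etherification of the phenoxide with the tertiary propargylic chloride, the standard entry to aryl 1,1-dimethylpropargyl ethers; MOM acetals and the aldehyde are inert to carbonate.

**Step 3**
Reactants: 4 4,6-bis(methoxymethoxy)-2-[(2-methylbut-3-yn-2-yl)oxy]benzaldehyde
Product: 6 2-hydroxy-4,6-bis(methoxymethoxy)-3-(3-methylbut-2-enyl)benzaldehyde, via 1,1-dimethylallyl ether 5 (not isolated)
Conditions: H2 (1 atm), Pd/CaCO3 poisoned with Pb(OAc)2 (Lindlar catalyst), quinoline, EtOAc, rt; filter, concentrate; then xylenes, 130 °C
Reagents that add atoms: none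
Why: Lindlar semi-hydrogenation should stop at the terminal alkene 5; its aromatic Claisen rearrangement ([3,3]) then goes to the only free ortho carbon, inverts the allyl unit to the linear prenyl group, and tautomerisation restores the chelated phenol. This places the free hydroxyl and the prenyl group side by side.

**Step 4**
Reactants: 6 2-hydroxy-4,6-bis(methoxymethoxy)-3-(3-methylbut-2-enyl)benzaldehyde
Product: 7 2-hydroxy-5-iodo-4,6-bis(methoxymethoxy)-3-(3-methylbut-2-enyl)benzaldehyde
Conditions: NIS (1.05 equiv), MeCN, −20 °C → 0 °C, dark
Reagents that add atoms: N-iodosuccinimide, O=C1CCC(=O)N1I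
Why: Electrophilic aromatic iodination at the single remaining ring C–H, para to the phenol and ortho to both acetal oxygens, so no regiochemical choice exists. Acid-free, cold conditions and the weakly nucleophilic chelated phenol are meant to let arene substitution outrun iodonium formation at the prenyl alkene.

**Step 5**
Reactants: 7 2-hydroxy-5-iodo-4,6-bis(methoxymethoxy)-3-(3-methylbut-2-enyl)benzaldehyde; 8 (E)-3-methylbut-1-enylboronic acid pinacol ester
Product: 9 2-hydroxy-4,6-bis(methoxymethoxy)-5-[(E)-3-methylbut-1-enyl]-3-(3-methylbut-2-enyl)benzaldehyde
Conditions: 8 (1.5 equiv), Pd(OAc)2 (5 mol%), 2-dicyclohexylphosphino-2',6'-dimethoxybiphenyl (SPhos, 10 mol%), K3PO4 (3 equiv), THF/H2O (10:1), 60 °C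
Reagents that add atoms: none
Why: Suzuki–Miyaura coupling with retention of the (E) geometry of the boronate; the bulky electron-rich biaryl phosphine is chosen for the di-ortho-substituted, electron-rich iodide, and the phenoxide, aldehyde and prenyl group are tolerated.

**Step 6**
Reactants: 10 2,4-dihydroxybenzaldehyde
Product: 11 2,4-bis(methoxymethoxy)benzaldehyde
Conditions: NaH (2.5 equiv), MOMCl (2.5 equiv), DMF, 0 °C → rt
Reagents that add atoms: chloromethyl methyl ether, COCCl
Why: Williamson-type O-alkylation; full deprotonation with NaH is used so that the chelated 2-hydroxyl is protected as well.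

**Step 7**
Reactants: 11 2,4-bis(methoxymethoxy)benzaldehyde
Product: 12 1-ethenyl-2,4-bis(methoxymethoxy)benzene
Conditions: Ph3PCH3Br (1.3 equiv), KOt-Bu (1.25 equiv), THF, 0 °C → rt
Reagents that add atoms: methyltriphenylphosphonium bromide, C[P+](c1ccccc1)(c1ccccc1)c1ccccc1.[Br-]
Why: Wittig methylenation with the non-stabilised ylide; the acetals are base-stable, and the acid-sensitive styrene is to be stored cold over a trace of base and used soon.

**Step 8**
Reactants: 9 2-hydroxy-4,6-bis(methoxymethoxy)-5-[(E)-3-methylbut-1-enyl]-3-(3-methylbut-2-enyl)benzaldehyde; 12 1-ethenyl-2,4-bis(methoxymethoxy)benzene; 13 trimethyl orthoformate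
Product: 16 (2S,4S)-2-[2,4-bis(methoxymethoxy)phenyl]-4-methoxy-5,7-bis(methoxymethoxy)-6-[(E)-3-methylbut-1-enyl]-8-(3-methylbut-2-enyl)chromane, via dimethyl acetal 14 (not isolated), via O-methyl oxocarbenium phosphate 15 (not isolated)
Conditions: 13 (3 equiv), 3,3'-bis(2,4,6-triisopropylphenyl)-1,1'-binaphthyl-2,2'-diyl hydrogen phosphate (10 mol%, enantiomer giving the (2S,4S)-adduct), 4 Å MS, PhMe, rt (acetal formation); then 12 (2 equiv), −30 °C
Reagents that add atoms: none
Why: Proposed new method: the phosphoric acid catalyses acetalisation of 9 by 13 to 14 and ionises 14 to the O-methyl oxocarbenium ion 15, the conjugate acid of the methoxy ortho-quinone methide, which stays paired with the chiral phosphate through its charge and a hydrogen bond from the acidic O1–H. The terminal carbon of 12 attacks C4 (C3–C4 bond) and the C2 benzylic cation so formed, stabilised by the two ring B oxygens, is captured by O1 (O1–C2 bond), a polar, asynchronous inverse-electron-demand hetero-[4+2]. The closest known reactions are the racemic Sc(OTf)3-catalysed coupling of salicylaldehydes, orthoformates and styrenes to 4-alkoxy-2-arylchromans and the chiral-phosphoric-acid-controlled [4+2] cycloadditions of ortho-quinone methides made from ortho-hydroxybenzyl alcohols; asymmetric induction on an alkoxy methide is the untested element. Ring C closes as a six-membered ring by attack of the phenol oxygen on the cationic C2, a 6-exo-trig closure onto the para-quinoid form of the cation and the second bond of the stepwise cycloaddition. C4 is set by the face of 15 left open by the phosphate in the C–C bond-forming event, and C2 follows in the closure through a chair-like transition state with aryl and methoxy both pseudo-equatorial, so that the 2,4-cis adduct is expected and (4S) is relayed to (2S). A trans adduct built on the same C4 face would carry (2R), so 16 is to be purified as the single cis diastereomer on Et3N-deactivated silica before C4 is levelled, with its enantiomeric purity checked at this stage. Regioselectivity follows from cation stability (only attack through the terminal carbon gives a doubly oxygen-stabilised benzylic cation) and the orientation of ring A from O1 being the only free phenol. Chemoselectivity needs 12 to outcompete the other alkenes, which its monosubstituted, donor-activated vinyl group and its excess secure, the C6 alkenyl group being 1,2-disubstituted and twisted by two ortho acetal groups and the prenyl group unconjugated; the weak Brønsted acid also spares the MOM acetals and the phenol–prenyl pair that a metal triflate could cyclise.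

**Step 9**
Reactants: 16 (2S,4S)-2-[2,4-bis(methoxymethoxy)phenyl]-4-methoxy-5,7-bis(methoxymethoxy)-6-[(E)-3-methylbut-1-enyl]-8-(3-methylbut-2-enyl)chromane
Product: 17 (2S)-2-[2,4-bis(methoxymethoxy)phenyl]-5,7-bis(methoxymethoxy)-6-[(E)-3-methylbut-1-enyl]-8-(3-methylbut-2-enyl)chroman-4-ol (mixture of C4 epimers)
Conditions: pyridinium p-toluenesulfonate (0.3 equiv), acetone/H2O (4:1), rt
Reagents that add atoms: water, O
Why: Acid-catalysed SN1 exchange at C4, whose cation is stabilised by three ring A oxygens and should form far more readily than one at C2 (aryl ether oxygen, weaker donor set), so C2 is untouched; MOM acetals need stronger acid, and the large excess of water should favour capture over loss of H3.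

**Step 10**
Reactants: 17 (2S)-2-[2,4-bis(methoxymethoxy)phenyl]-5,7-bis(methoxymethoxy)-6-[(E)-3-methylbut-1-enyl]-8-(3-methylbut-2-enyl)chroman-4-ol
Product: 18 (2S)-2-[2,4-bis(methoxymethoxy)phenyl]-5,7-bis(methoxymethoxy)-6-[(E)-3-methylbut-1-enyl]-8-(3-methylbut-2-enyl)chroman-4-one
Conditions: Dess–Martin periodinane (1.3 equiv), pyridine (3 equiv), CH2Cl2, 0 °C → rt
Reagents that add atoms: none
Why: Dess–Martin oxidation of a secondary benzylic alcohol under buffered, non-acidic conditions that leave alkenes, acetals and C2 alone; both C4 epimers converge on one ketone.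

**Step 11**
Reactants: 18 (2S)-2-[2,4-bis(methoxymethoxy)phenyl]-5,7-bis(methoxymethoxy)-6-[(E)-3-methylbut-1-enyl]-8-(3-methylbut-2-enyl)chroman-4-one
Product: 19 (2S)-2-(2,4-dihydroxyphenyl)-5,7-dihydroxy-6-[(E)-3-methylbut-1-enyl]-8-(3-methylbut-2-enyl)chroman-4-one
Conditions: HCl (1.25 M in MeOH), THF, 40 °C, stopped at full conversion
Reagents that add atoms: none
Why: Acid-catalysed transacetalisation of the four MOM ethers to methanol, the usual unmasking of prenylated flavanones; the C4 carbonyl makes ring A a vinylogous ester array, which should lower the tendency of the side chains and of O1–C2 to ionise.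

## Compound list

1 | 2,4,6-trihydroxybenzaldehyde | O=Cc1c(O)cc(O)cc1O | starting material
2 | 2-hydroxy-4,6-bis(methoxymethoxy)benzaldehyde | COCOc1cc(O)c(C=O)c(OCOC)c1 | intermediate
3 | 3-chloro-3-methylbut-1-yne | CC(C)(Cl)C#C | starting material
4 | 4,6-bis(methoxymethoxy)-2-[(2-methylbut-3-yn-2-yl)oxy]benzaldehyde | COCOc1cc(OC(C)(C)C#C)c(C=O)c(OCOC)c1 | intermediate
5 | 4,6-bis(methoxymethoxy)-2-[(2-methylbut-3-en-2-yl)oxy]benzaldehyde (not isolated) | COCOc1cc(OC(C)(C)C=C)c(C=O)c(OCOC)c1 | intermediate
6 | 2-hydroxy-4,6-bis(methoxymethoxy)-3-(3-methylbut-2-enyl)benzaldehyde | CC(C)=CCc1c(OCOC)cc(OCOC)c(C=O)c1O | intermediate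
7 | 2-hydroxy-5-iodo-4,6-bis(methoxymethoxy)-3-(3-methylbut-2-enyl)benzaldehyde | CC(C)=CCc1c(OCOC)c(I)c(OCOC)c(C=O)c1O | intermediate
8 | (E)-3-methylbut-1-enylboronic acid pinacol ester | CC(C)/C=C/B1OC(C)(C)C(C)(C)O1 | starting material
9 | 2-hydroxy-4,6-bis(methoxymethoxy)-5-[(E)-3-methylbut-1-enyl]-3-(3-methylbut-2-enyl)benzaldehyde | CC(C)=CCc1c(OCOC)c(/C=C/C(C)C)c(OCOC)c(C=O)c1O | intermediate
10 | 2,4-dihydroxybenzaldehyde | O=Cc1ccc(O)cc1O | starting material
11 | 2,4-bis(methoxymethoxy)benzaldehyde | COCOc1ccc(C=O)c(OCOC)c1 | intermediate
12 | 1-ethenyl-2,4-bis(methoxymethoxy)benzene | C=Cc1ccc(OCOC)cc1OCOC | intermediate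
13 | trimethyl orthoformate | COC(OC)OC | starting material
14 | 2-(dimethoxymethyl)-3,5-bis(methoxymethoxy)-4-[(E)-3-methylbut-1-enyl]-6-(3-methylbut-2-enyl)phenol (not isolated) | CC(C)=CCc1c(OCOC)c(/C=C/C(C)C)c(OCOC)c(C(OC)OC)c1O | intermediate
15 | (E)-{[2-hydroxy-4,6-bis(methoxymethoxy)-5-[(E)-3-methylbut-1-enyl]-3-(3-methylbut-2-enyl)phenyl]methylidene}(methyl)oxonium, ion-paired with the chiral phosphate (not isolated) | C/[O+]=C/c1c(O)c(CC=C(C)C)c(OCOC)c(/C=C/C(C)C)c1OCOC | intermediate
16 | (2S,4S)-2-[2,4-bis(methoxymethoxy)phenyl]-4-methoxy-5,7-bis(methoxymethoxy)-6-[(E)-3-methylbut-1-enyl]-8-(3-methylbut-2-enyl)chromane | CC(C)=CCc1c(OCOC)c(/C=C/C(C)C)c(OCOC)c2c1O[C@H](c1ccc(OCOC)cc1OCOC)C[C@@H]2OC | intermediate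
17 | (2S)-2-[2,4-bis(methoxymethoxy)phenyl]-5,7-bis(methoxymethoxy)-6-[(E)-3-methylbut-1-enyl]-8-(3-methylbut-2-enyl)chroman-4-ol (C4 epimers) | CC(C)=CCc1c(OCOC)c(/C=C/C(C)C)c(OCOC)c2c1O[C@H](c1ccc(OCOC)cc1OCOC)CC2O | intermediate
18 | (2S)-2-[2,4-bis(methoxymethoxy)phenyl]-5,7-bis(methoxymethoxy)-6-[(E)-3-methylbut-1-enyl]-8-(3-methylbut-2-enyl)chroman-4-one | CC(C)=CCc1c(OCOC)c(/C=C/C(C)C)c(OCOC)c2c1O[C@H](c1ccc(OCOC)cc1OCOC)CC2=O | intermediate
19 | (2S)-2-(2,4-dihydroxyphenyl)-5,7-dihydroxy-6-[(E)-3-methylbut-1-enyl]-8-(3-methylbut-2-enyl)chroman-4-one | CC(C)=CCc1c(O)c(/C=C/C(C)C)c(O)c2c1O[C@H](c1ccc(O)cc1O)CC2=O | target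

## Step count and least certain steps

Total: 11 steps. Longest linear sequence: 9 steps (steps 1–5 and 8–11, from 1); the ring B branch contributes steps 6 and 7.

**Step 8 (key step, proposed new method).** The most likely failure is poor facial selectivity, because the alkoxy methide cation offers the phosphate only one hydrogen-bond anchor. Further risks are erosion of C2 by reversible O1–C2 ionisation of the product, a low cis preference, and acid-induced oligomerisation of 12.

Fallback by known chemistry, setting out from 9, 12 and 13: the three are combined under Sc(OTf)3 (5 mol%) in CH2Cl2 at 0 °C, the established racemic cycloaddition. This should give 16 together with its mirror image, (2R,4R)-2-[2,4-bis(methoxymethoxy)phenyl]-4-methoxy-5,7-bis(methoxymethoxy)-6-[(E)-3-methylbut-1-enyl]-8-(3-methylbut-2-enyl)chromane F1. Hydrolysis as in step 9 gives 17 with (2R)-2-[2,4-bis(methoxymethoxy)phenyl]-5,7-bis(methoxymethoxy)-6-[(E)-3-methylbut-1-enyl]-8-(3-methylbut-2-enyl)chroman-4-ol F2. Oxidation as in step 10 gives 18 with (2R)-2-[2,4-bis(methoxymethoxy)phenyl]-5,7-bis(methoxymethoxy)-6-[(E)-3-methylbut-1-enyl]-8-(3-methylbut-2-enyl)chroman-4-one F3. Preparative HPLC on amylose tris(3,5-dimethylphenylcarbamate) then separates 18 from F3, and the route is rejoined at 18.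

**Step 4.** Iodonium capture by the prenyl alkene, followed by ring closure through the neighbouring phenol (iodoetherification), may compete with arene substitution, because both sites are electron-rich.

Fallback, setting out from 6: the internal nucleophile is masked. Acetylation (Ac2O, pyridine, 4-dimethylaminopyridine) gives 2-formyl-3,5-bis(methoxymethoxy)-6-(3-methylbut-2-enyl)phenyl acetate F4. Iodination (NIS, CF3CO2H 10 mol%, MeCN, 0 °C) gives 2-formyl-4-iodo-3,5-bis(methoxymethoxy)-6-(3-methylbut-2-enyl)phenyl acetate F5. Methanolysis (K2CO3, MeOH, 0 °C) returns the route to 7.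

**Step 9.** The C4 cation may lose H3 to give the flav-3-ene instead of being hydrated, or prolonged acid may begin to open O1–C2 and scramble C2.

Fallback, setting out from 16 and returning at 18: the heterolysis–hydration–oxidation sequence is replaced by direct hydride abstraction. DDQ in CH2Cl2/pH 7 phosphate buffer at 0 °C (the oxidative cleavage of electron-rich benzylic ethers) should convert the C4 methyl ether through its hemiketal into the ketone. No new isolated compound is involved. Over-oxidation at the C2–H of the ring B benzylic ether is the risk to be watched.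

**Step 11.** Protic acid may also protonate the prenyl or C6 alkene (chroman formation with O7–H, methanol addition) or ionise O1–C2 once ring B is a free resorcinol, with partial loss of enantiomeric purity.

Fallback, setting out from 18 and returning at 19: the acetals are cleaved by Lewis-acid-assisted thiolysis in an aprotic medium (ZnBr2, n-PrSH, CH2Cl2, 0 °C). This is a different bond-breaking mechanism that generates no Brønsted acid and no solvolytic medium. No new isolated compound is involved.

## Further compounds

F1 | step 8 | (2R,4R)-2-[2,4-bis(methoxymethoxy)phenyl]-4-methoxy-5,7-bis(methoxymethoxy)-6-[(E)-3-methylbut-1-enyl]-8-(3-methylbut-2-enyl)chromane | CC(C)=CCc1c(OCOC)c(/C=C/C(C)C)c(OCOC)c2c1O[C@@H](c1ccc(OCOC)cc1OCOC)C[C@H]2OC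
F2 | step 8 | (2R)-2-[2,4-bis(methoxymethoxy)phenyl]-5,7-bis(methoxymethoxy)-6-[(E)-3-methylbut-1-enyl]-8-(3-methylbut-2-enyl)chroman-4-ol (C4 epimers) | CC(C)=CCc1c(OCOC)c(/C=C/C(C)C)c(OCOC)c2c1O[C@@H](c1ccc(OCOC)cc1OCOC)CC2O
F3 | step 8 | (2R)-2-[2,4-bis(methoxymethoxy)phenyl]-5,7-bis(methoxymethoxy)-6-[(E)-3-methylbut-1-enyl]-8-(3-methylbut-2-enyl)chroman-4-one | CC(C)=CCc1c(OCOC)c(/C=C/C(C)C)c(OCOC)c2c1O[C@@H](c1ccc(OCOC)cc1OCOC)CC2=O
F4 | step 4 | 2-formyl-3,5-bis(methoxymethoxy)-6-(3-methylbut-2-enyl)phenyl acetate | CC(C)=CCc1c(OCOC)cc(OCOC)c(C=O)c1OC(C)=O
F5 | step 4 | 2-formyl-4-iodo-3,5-bis(methoxymethoxy)-6-(3-methylbut-2-enyl)phenyl acetate | CC(C)=CCc1c(OCOC)c(I)c(OCOC)c(C=O)c1OC(C)=O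
F0 | step 9 | none | none
F0 | step 11 | none | none
A1 | alternative 1 | (2S)-2-[2,4-bis(methoxymethoxy)phenyl]-5,7-dihydroxy-8-(3-methylbut-2-enyl)chroman-4-one | CC(C)=CCc1c(O)cc(O)c2c1O[C@H](c1ccc(OCOC)cc1OCOC)CC2=O
A2 | alternative 1 | (2S)-2-[2,4-bis(methoxymethoxy)phenyl]-6-[1-(2,2-dimethyl-4-oxo-4H-1,3-dioxin-6-yl)-4-methylpent-3-enyl]-2,3-dihydro-4H-pyran-4-one | CC(C)=CCC(C1=CC(=O)OC(C)(C)O1)C1=CC(=O)C[C@@H](c2ccc(OCOC)cc2OCOC)O1
A3 | alternative 2 | 5-ethoxy-4-[(E)-3-methylbut-1-enyl]-2-(3-methylbut-2-enyl)-3-(triisopropylsilyloxy)phenol | CC(C)=CCc1c(O[Si](C(C)C)(C(C)C)C(C)C)c(/C=C/C(C)C)c(OCC)cc1O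
A4 | alternative 2 | 3-ethoxy-2-[(E)-3-methylbut-1-enyl]cyclobut-2-en-1-one | CCOC1=C(/C=C/C(C)C)C(=O)C1
A5 | alternative 2 | triisopropyl[(5-methylhex-4-en-1-yn-1-yl)oxy]silane | CC(C)=CCC#CO[Si](C(C)C)(C(C)C)C(C)C
A6 | alternative 3 | (2S)-2-[2,4-bis(tert-butyldimethylsilyloxy)phenyl]-5,7-bis(tert-butyldimethylsilyloxy)-6-[(E)-3-methylbut-1-enyl]-8-(3-methylbut-2-enyl)chroman-4-one | CC(C)=CCc1c(O[Si](C)(C)C(C)(C)C)c(/C=C/C(C)C)c(O[Si](C)(C)C(C)(C)C)c2c1O[C@H](c1ccc(O[Si](C)(C)C(C)(C)C)cc1O[Si](C)(C)C(C)(C)C)CC2=O
A7 | alternative 3 | 2-diazo-1-[2-{[2,4-bis(tert-butyldimethylsilyloxy)phenyl]methoxy}-4,6-bis(tert-butyldimethylsilyloxy)-5-[(E)-3-methylbut-1-enyl]-3-(3-methylbut-2-enyl)phenyl]ethan-1-one | CC(C)=CCc1c(O[Si](C)(C)C(C)(C)C)c(/C=C/C(C)C)c(O[Si](C)(C)C(C)(C)C)c(C(=O)C=[N+]=[N-])c1OCc1ccc(O[Si](C)(C)C(C)(C)C)cc1O[Si](C)(C)C(C)(C)C
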